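Ring B of the target hides a cyclohexene retron: the bonds C5–C10 and C8–C9 flank C9–C10, so cutting both opens rings A and B together to an acyclic trienal in which C5=C6–C7=C8 is an (E,E)-diene, C9=C10 an (E)-enal and the four carbons C1–C4, with the two methyl groups on C4, the connecting tether. A single iminium-catalysed intramolecular Diels–Alder reaction of this (2E,8E,10E)-trienal therefore makes both rings, two C–C bonds and the trans C5/C10 fusion in one absolute sense; C8 and C9 later become sp2, so only the C5/C10 pair must be controlled. Stereospecific alkene syntheses deliver the trienal, and propargylation plus carboalumination/cross-coupling adds C12–C18.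

Key step: step 7

Remark (numbering): ring carbons are C1–C10 as in drimanes (C4 carries the gem-dimethyl group, C10 the angular methyl), C11 is the carbon on C9, and the chain runs on as C12–C18 with C18 the carboxyl carbon; β is the face of the C10 methyl group.

Remark (chain stereocentre): the hydroxymethyl carbon of methyl 3-hydroxy-2-methylpropanoate ends as the carboxyl carbon C18 and its ester carbon as C16, so the (S)-ester is the enantiomer that maps onto (17R); the (R)-ester would give the 17-epimer.

Step 1
Reactants: 1 isobutyronitrile; 2 (5-iodopent-1-yn-1-yl)trimethylsilane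
Product: 4 2,2-dimethyl-7-(trimethylsilyl)hept-6-ynenitrile, via lithiated nitrile 3 (not isolated)
Conditions: LiN(i-Pr)2 (commercial solution, 1.05 equiv), THF, −78 °C; then 2, −78 °C → rt
Reagents that add atoms: none
Why: SN2 alkylation of the lithiated tertiary nitrile with a primary iodide is a standard route to a quaternary carbon (the future C4 with both methyl groups), and the silyl cap keeps the alkyne from quenching the carbanion.

Step 2
Reactants: 4 2,2-dimethyl-7-(trimethylsilyl)hept-6-ynenitrile
Product: 6 2,2-dimethyl-7-(trimethylsilyl)hept-6-ynal, via aluminium aldimine 5 (not isolated)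
Conditions: i-Bu2AlH (1.2 equiv), toluene, −78 °C; then 1 M HCl, 0 °C
Reagents that add atoms: water, O
Why: Hydride addition of i-Bu2AlH to a nitrile stops at the N-aluminio aldimine, which aqueous acid hydrolyses to the aldehyde, so over-reduction is excluded and the silylalkyne is untouched at low temperature (nitrile-to-aldehyde reduction).

Step 3
Reactants: 6 2,2-dimethyl-7-(trimethylsilyl)hept-6-ynal
Product: 7 [(7E)-8-iodo-6,6-dimethyloct-7-en-1-yn-1-yl]trimethylsilane
Conditions: CrCl2 (6 equiv), CHI3 (2 equiv), THF/1,4-dioxane, 0 °C → rt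
Reagents that add atoms: iodoform, IC(I)I
Why: The Takai olefination converts aldehydes into (E)-vinyl iodides through a geminal dichromium reagent, and the quaternary α-carbon should reinforce the E preference while excluding enolisation, which fixes the C5=C6 geometry of the later diene.

Step 4
Reactants: 7 [(7E)-8-iodo-6,6-dimethyloct-7-en-1-yn-1-yl]trimethylsilane; 8 (E)-prop-1-en-1-ylboronic acid
Product: 10 (7E,9E)-6,6-dimethylundeca-7,9-dien-1-yne, via silyl dienyne 9 (not isolated)
Conditions: Pd(PPh3)4 (5 mol %), K2CO3 (3 equiv), THF/H2O, 50 °C; then MeOH, rt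
Reagents that add atoms: none
Why: Suzuki–Miyaura coupling of two (E)-alkenyl partners proceeds with retention at both double bonds and should give the (E,E)-diene stereospecifically, after which methanolic carbonate in the same flask cleaves the alkynyl C–Si bond.

Step 5
Reactants: 10 (7E,9E)-6,6-dimethylundeca-7,9-dien-1-yne
Product: 13 (2E,8E,10E)-3,7,7-trimethyldodeca-2,8,10-trien-1-ol, via alkenylalane 11 (not isolated), via lithium alanate 12 (not isolated)
Conditions: AlMe3 (2 equiv), Cp2ZrCl2 (0.25 equiv), CH2Cl2, 0 °C → rt; volatiles removed in vacuo; n-BuLi, THF/hexane, −78 °C; (CH2O)n, −78 °C → rt; dilute HCl work-up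
Reagents that add atoms: trimethylaluminium, C[Al](C)C; formaldehyde (from paraformaldehyde), C=O
Why: Zirconium-catalysed carboalumination adds CH3 and Al syn across the terminal alkyne with Al at the terminus, and hydroxymethylation of the derived alanate occurs with retention, so the trisubstituted C2=C3 bond (the later C9=C10 dienophile) should form as the E isomer only while the internal diene is not carbometallated.

Step 6
Reactants: 13 (2E,8E,10E)-3,7,7-trimethyldodeca-2,8,10-trien-1-ol
Product: 14 (2E,8E,10E)-3,7,7-trimethyldodeca-2,8,10-trienal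
Conditions: MnO2 (activated, 15 equiv), CH2Cl2, rt
Reagents that add atoms: none
Why: Activated MnO2 oxidises primary allylic alcohols to enals under neutral heterogeneous conditions, which should leave the 2E geometry and the diene unchanged (allylic oxidation).

Step 7
Reactants: 14 (2E,8E,10E)-3,7,7-trimethyldodeca-2,8,10-trienal
Product: 17 (1S,2S,4aS,8aS)-2,5,5,8a-tetramethyl-1,2,4a,5,6,7,8,8a-octahydronaphthalene-1-carbaldehyde [trans-fused drim-6-en-11-al with 8β-CH3 and 9β-CHO], via iminium ion 15 (not isolated), via adduct iminium 16 (not isolated)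
Conditions: (2S,5S)-5-benzyl-2-tert-butyl-3-methylimidazolidin-4-one·CF3SO3H (second-generation imidazolidinone catalyst, 20 mol %), MeCN/H2O (98:2), 0 °C → rt
Reagents that add atoms: none
Why: Proposed new method: the amine salt condenses with enal 14 to the E-iminium ion 15, whose lowered LUMO lets the C9=C10 unit add across the C5–C8 diene in a concerted, asynchronous [4+2] in which the bond to the β-carbon (C5–C10) runs ahead of C8–C9, and hydrolysis of 16 returns the catalyst and 17. The closest known reaction type is the imidazolidinone-catalysed type 1 intramolecular Diels–Alder reaction of β-monosubstituted (2E)-trienals with a distal (E,E)-diene to trans-fused bicycles, together with thermal cyclisations of this kind that create an angular methyl group; what is untested is the iminium ion of a β,β-disubstituted enal as a dienophile that builds quaternary C10. Ring B closes as the cyclohexene of the cycloaddition through both new bonds, and ring A closes as a six-membered carbocycle through C5–C10 alone, its C1–C4 tether folded chair-like and exo to the diene (fused 1,7,9-decatriene mode). C10 and C5 are set by the catalyst, whose benzyl group covers one face of the iminium π system so that the diene adds to the open face (the usual shielding model predicts 5S,10S for the (2S,5S) catalyst, and the (2R,5R) catalyst would be taken if the sense proved opposite), while C9 and C8 follow from suprafacial addition with retention of the 2E and 10E geometries and from the endo orientation (CHO cis to both the C10 and the C8 methyl groups). The step needs endo selectivity, which puts the iminium carbon under the diene and the tether outside and so gives the trans fusion (C5–H anti to C10–CH3), and it needs one π face; the defined (2E,8E,10E) geometry from steps 3–5, the four-atom tether that allows only the fused mode and the gem-dimethyl group at C4, which favours the coiled conformer (Thorpe–Ingold effect), support the former. Because C8 and C9 are flattened later, erosion at these two centres matters only where it changes the C5/C10 relationship.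

Step 8
Reactants: 17 trans-fused drim-6-en-11-al (8β-CH3, 9β-CHO)
Product: 18 (1S,2S,4aS,8aS)-2,5,5,8a-tetramethyldecahydronaphthalene-1-carbaldehyde
Conditions: H2 (1 atm), Pd/C (10 wt %), EtOAc, rt
Reagents that add atoms: none
Why: Heterogeneous hydrogenation saturates the cis-disubstituted C6=C7 bond and leaves the aldehyde alone in an aprotic solvent, and any epimerisation at C8 or C9 on the catalyst is harmless because both carbons become sp2 in step 9.

Step 9
Reactants: 18 (1S,2S,4aS,8aS)-2,5,5,8a-tetramethyldecahydronaphthalene-1-carbaldehyde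
Product: 19 (4aS,8aS)-2,5,5,8a-tetramethyl-3,4,4a,5,6,7,8,8a-octahydronaphthalene-1-carbaldehyde [drim-8-en-11-al]
Conditions: 2-iodoxybenzoic acid (IBX, 2 equiv), toluene/DMSO (2:1), 75 °C
Reagents that add atoms: none
Why: IBX-mediated dehydrogenation of aldehydes to enals proceeds through the enol and loss of a β-hydrogen, and since C9 holds the only α-hydrogen and C8 the only β-hydrogen the tetrasubstituted C8=C9 enal is the single possible product.

Step 10
Reactants: 19 drim-8-en-11-al
Product: 20 [(4aS,8aS)-2,5,5,8a-tetramethyl-3,4,4a,5,6,7,8,8a-octahydronaphthalen-1-yl]methanol [drim-8-en-11-ol]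
Conditions: NaBH4, CeCl3·7H2O, MeOH, 0 °C
Reagents that add atoms: none
Why: Luche reduction delivers hydride 1,2 to the hindered enal and gives the primary allylic alcohol without touching the tetrasubstituted alkene.

Step 11
Reactants: 20 drim-8-en-11-ol
Product: 21 11-bromodrim-8-ene [(4aS,8aS)-1-(bromomethyl)-2,5,5,8a-tetramethyl-3,4,4a,5,6,7,8,8a-octahydronaphthalene]
Conditions: CBr4, PPh3, CH2Cl2, 0 °C; used without storage
Reagents that add atoms: carbon tetrabromide, BrC(Br)(Br)Br
Why: The Appel reaction converts the primary allylic alcohol into the bromide under neutral conditions by SN2 displacement of the oxyphosphonium group, which avoids acid-induced ionisation of this allylic system.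

Step 12
Reactants: 21 11-bromodrim-8-ene; 22 trimethyl(prop-1-yn-1-yl)silane
Product: 25 (4aS,8aS)-1-(but-3-yn-1-yl)-2,5,5,8a-tetramethyl-3,4,4a,5,6,7,8,8a-octahydronaphthalene, via lithiated silylpropyne 23 (not isolated), via silyl alkyne 24 (not isolated)
Conditions: 22, n-BuLi, THF, −78 → −20 °C; then 21, −78 °C → rt; then MeOH, K2CO3, rt
Reagents that add atoms: none
Why: 3-Lithio-1-(trimethylsilyl)propyne alkylates primary allylic bromides at its propargylic carbon by SN2 substitution (the silyl group suppresses allenic products and SN2′ attack at fully substituted C8 is disfavoured), and methanolic carbonate then removes the silyl group to expose the terminal alkyne that carries C12–C14.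

Step 13
Reactants: 26 methyl (S)-3-hydroxy-2-methylpropanoate
Product: 27 methyl (S)-3-[(tert-butyldimethylsilyl)oxy]-2-methylpropanoate
Conditions: TBSCl, imidazole, CH2Cl2, rt
Reagents that add atoms: tert-butyldimethylsilyl chloride, CC(C)(C)[Si](C)(C)Cl
Why: Silylation of the primary alcohol with TBSCl and imidazole is routine and does not involve the stereocentre.

Step 14
Reactants: 27 methyl (S)-3-[(tert-butyldimethylsilyl)oxy]-2-methylpropanoate
Product: 29 (S)-3-[(tert-butyldimethylsilyl)oxy]-2-methylpropanal, via aluminium hemiacetal 28 (not isolated)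
Conditions: i-Bu2AlH (1.05 equiv), CH2Cl2, −78 °C; MeOH quench, aq. potassium sodium tartrate; used crude
Reagents that add atoms: none
Why: At −78 °C i-Bu2AlH adds once to the ester and the tetrahedral aluminium hemiacetal survives until work-up, giving the aldehyde without base and therefore without epimerisation of the α-stereocentre (partial ester reduction).

Step 15
Reactants: 29 (S)-3-[(tert-butyldimethylsilyl)oxy]-2-methylpropanal
Product: 30 tert-butyl{[(2R,3E)-4-iodo-2-methylbut-3-en-1-yl]oxy}dimethylsilane
Conditions: CrCl2 (6 equiv), CHI3 (2 equiv), THF, 0 °C → rt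
Reagents that add atoms: iodoform, IC(I)I
Why: Takai olefination under non-basic chromium conditions gives the (E)-vinyl iodide and preserves α-stereocentres of aldehydes, so the future C17 keeps its configuration (the descriptor changes to R only through priorities) and C15=C16 is set E.

Step 16
Reactants: 25 the but-3-ynyl drimene; 30 the (2R,3E)-vinyl iodide
Product: 32 tert-butyl{[(2R,3E,5E)-2,6-dimethyl-8-[(4aS,8aS)-2,5,5,8a-tetramethyl-3,4,4a,5,6,7,8,8a-octahydronaphthalen-1-yl]octa-3,5-dien-1-yl]oxy}dimethylsilane, via alkenylalane 31 (not isolated)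
Conditions: 25, AlMe3 (2 equiv), Cp2ZrCl2 (0.3 equiv), CH2Cl2, rt; volatiles removed in vacuo; then 30, Pd(PPh3)4 (5 mol %), ZnCl2 (co-catalyst), THF, rt
Reagents that add atoms: trimethylaluminium, C[Al](C)C
Why: Syn carboalumination sets the 13E geometry together with the C13 methyl group, and the palladium-catalysed Negishi-type coupling of the alkenylalane with the (E)-vinyl iodide forms C14–C15 with retention at both partners, so the 13E,15E-diene should arise without touching C17.

Step 17
Reactants: 32 the silyl ether of the full skeleton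
Product: 33 (2R,3E,5E)-2,6-dimethyl-8-[(4aS,8aS)-2,5,5,8a-tetramethyl-3,4,4a,5,6,7,8,8a-octahydronaphthalen-1-yl]octa-3,5-dien-1-ol
Conditions: Bu4NF, THF, 0 °C → rt
Reagents that add atoms: none
Why: Fluoride cleaves the primary silyl ether selectively, and the substrate carries no acidic or fluoride-sensitive group.

Step 18
Reactants: 33 the primary alcohol
Product: 35 (2R,3E,5E)-2,6-dimethyl-8-[(4aS,8aS)-2,5,5,8a-tetramethyl-3,4,4a,5,6,7,8,8a-octahydronaphthalen-1-yl]octa-3,5-dienoic acid, via aldehyde 34 (not isolated)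
Conditions: TEMPO (0.2 equiv), PhI(OAc)2 (1.2 equiv), CH2Cl2, rt; then t-BuOH/H2O, 2-methylbut-2-ene (excess), NaH2PO4, NaClO2, 0 °C
Reagents that add atoms: sodium chlorite, [Na+].[O-]Cl=O
Why: Oxoammonium oxidation (TEMPO, PhI(OAc)2) stops at the aldehyde and the Pinnick oxidation then converts it into the acid at pH 4–5 in the same flask, a sequence mild enough that the α-stereocentre C17 and the skipped 15E double bond should survive, with 2-methylbut-2-ene trapping hypochlorite before it can reach the alkenes.

Compound list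

1 | isobutyronitrile (2-methylpropanenitrile) | CC(C)C#N | starting material
2 | (5-iodopent-1-yn-1-yl)trimethylsilane | C[Si](C)(C)C#CCCCI | starting material
3 | lithium 2-cyanopropan-2-ide (lithiated 1, formed in situ) | [Li+].C[C-](C)C#N | intermediate
4 | 2,2-dimethyl-7-(trimethylsilyl)hept-6-ynenitrile | N#CC(C)(C)CCCC#C[Si](C)(C)C | intermediate
5 | N-(diisobutylaluminio) aldimine of 6 (formed in situ) | CC(C)C[Al](CC(C)C)N=CC(C)(C)CCCC#C[Si](C)(C)C | intermediate
6 | 2,2-dimethyl-7-(trimethylsilyl)hept-6-ynal | O=CC(C)(C)CCCC#C[Si](C)(C)C | intermediate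
7 | [(7E)-8-iodo-6,6-dimethyloct-7-en-1-yn-1-yl]trimethylsilane | I/C=C/C(C)(C)CCCC#C[Si](C)(C)C | intermediate
8 | (E)-prop-1-en-1-ylboronic acid | C/C=C/B(O)O | starting material
9 | trimethyl[(7E,9E)-6,6-dimethylundeca-7,9-dien-1-yn-1-yl]silane (formed in situ) | C/C=C/C=C/C(C)(C)CCCC#C[Si](C)(C)C | intermediate
10 | (7E,9E)-6,6-dimethylundeca-7,9-dien-1-yne | C/C=C/C=C/C(C)(C)CCCC#C | intermediate
11 | dimethyl[(1E,7E,9E)-2,6,6-trimethylundeca-1,7,9-trien-1-yl]alumane (formed in situ) | C[Al](C)/C=C(\C)CCCC(C)(C)/C=C/C=C/C | intermediate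
12 | lithium butyl(dimethyl)[(1E,7E,9E)-2,6,6-trimethylundeca-1,7,9-trien-1-yl]aluminate (formed in situ) | [Li+].CCCC[Al-](C)(C)/C=C(\C)CCCC(C)(C)/C=C/C=C/C | intermediate
13 | (2E,8E,10E)-3,7,7-trimethyldodeca-2,8,10-trien-1-ol | OC/C=C(\C)CCCC(C)(C)/C=C/C=C/C | intermediate
14 | (2E,8E,10E)-3,7,7-trimethyldodeca-2,8,10-trienal (precursor of the key step) | O=C/C=C(\C)CCCC(C)(C)/C=C/C=C/C | intermediate
15 | E-iminium triflate of 14 with the (2S,5S)-imidazolidinone (formed in situ) | C/C=C/C=C/C(C)(C)CCC/C(C)=C/C=[N+]1\[C@@H](Cc2ccccc2)C(=O)N(C)[C@H]1C(C)(C)C.[O-]S(=O)(=O)C(F)(F)F | intermediate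
16 | iminium triflate of cycloadduct 17 with the (2S,5S)-imidazolidinone (formed in situ) | C[C@@H]1[C@H](/C=[N+]2\[C@@H](Cc3ccccc3)C(=O)N(C)[C@H]2C(C)(C)C)[C@@]4(C)CCCC(C)(C)[C@@H]4C=C1.[O-]S(=O)(=O)C(F)(F)F | intermediate
17 | (1S,2S,4aS,8aS)-2,5,5,8a-tetramethyl-1,2,4a,5,6,7,8,8a-octahydronaphthalene-1-carbaldehyde (trans-fused drim-6-en-11-al; 5α-H, 8β-CH3, 9β-CHO, 10β-CH3; product of the key step) | C[C@@H]1[C@H](C=O)[C@@]2(C)CCCC(C)(C)[C@@H]2C=C1 | intermediate
18 | (1S,2S,4aS,8aS)-2,5,5,8a-tetramethyldecahydronaphthalene-1-carbaldehyde | C[C@@H]1[C@H](C=O)[C@@]2(C)CCCC(C)(C)[C@@H]2CC1 | intermediate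
19 | (4aS,8aS)-2,5,5,8a-tetramethyl-3,4,4a,5,6,7,8,8a-octahydronaphthalene-1-carbaldehyde (drim-8-en-11-al) | CC1=C(C=O)[C@@]2(C)CCCC(C)(C)[C@@H]2CC1 | intermediate
20 | [(4aS,8aS)-2,5,5,8a-tetramethyl-3,4,4a,5,6,7,8,8a-octahydronaphthalen-1-yl]methanol (drim-8-en-11-ol) | CC1=C(CO)[C@@]2(C)CCCC(C)(C)[C@@H]2CC1 | intermediate
21 | 11-bromodrim-8-ene (5α-H, 10β-CH3) | CC1=C(CBr)[C@@]2(C)CCCC(C)(C)[C@@H]2CC1 | intermediate
22 | trimethyl(prop-1-yn-1-yl)silane | CC#C[Si](C)(C)C | starting material
23 | [3-(trimethylsilyl)prop-2-yn-1-yl]lithium (formed in situ) | [Li]CC#C[Si](C)(C)C | intermediate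
24 | trimethyl{4-[(4aS,8aS)-2,5,5,8a-tetramethyl-3,4,4a,5,6,7,8,8a-octahydronaphthalen-1-yl]but-1-yn-1-yl}silane (formed in situ) | CC1=C(CCC#C[Si](C)(C)C)[C@@]2(C)CCCC(C)(C)[C@@H]2CC1 | intermediate
25 | (4aS,8aS)-1-(but-3-yn-1-yl)-2,5,5,8a-tetramethyl-3,4,4a,5,6,7,8,8a-octahydronaphthalene | CC1=C(CCC#C)[C@@]2(C)CCCC(C)(C)[C@@H]2CC1 | intermediate
26 | methyl (S)-3-hydroxy-2-methylpropanoate | COC(=O)[C@@H](C)CO | starting material
27 | methyl (S)-3-[(tert-butyldimethylsilyl)oxy]-2-methylpropanoate | COC(=O)[C@@H](C)CO[Si](C)(C)C(C)(C)C | intermediate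
28 | diisobutylaluminium hemiacetal of 29 (formed in situ, mixture at the hemiacetal carbon) | COC(O[Al](CC(C)C)CC(C)C)[C@@H](C)CO[Si](C)(C)C(C)(C)C | intermediate
29 | (S)-3-[(tert-butyldimethylsilyl)oxy]-2-methylpropanal | O=C[C@@H](C)CO[Si](C)(C)C(C)(C)C | intermediate
30 | tert-butyl{[(2R,3E)-4-iodo-2-methylbut-3-en-1-yl]oxy}dimethylsilane | I/C=C/[C@@H](C)CO[Si](C)(C)C(C)(C)C | intermediate
31 | dimethyl{(1E)-2-methyl-4-[(4aS,8aS)-2,5,5,8a-tetramethyl-3,4,4a,5,6,7,8,8a-octahydronaphthalen-1-yl]but-1-en-1-yl}alumane (formed in situ) | CC1=C(CC/C(C)=C/[Al](C)C)[C@@]2(C)CCCC(C)(C)[C@@H]2CC1 | intermediate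
32 | tert-butyl{[(2R,3E,5E)-2,6-dimethyl-8-[(4aS,8aS)-2,5,5,8a-tetramethyl-3,4,4a,5,6,7,8,8a-octahydronaphthalen-1-yl]octa-3,5-dien-1-yl]oxy}dimethylsilane | CC1=C(CC/C(C)=C/C=C/[C@@H](C)CO[Si](C)(C)C(C)(C)C)[C@@]2(C)CCCC(C)(C)[C@@H]2CC1 | intermediate
33 | (2R,3E,5E)-2,6-dimethyl-8-[(4aS,8aS)-2,5,5,8a-tetramethyl-3,4,4a,5,6,7,8,8a-octahydronaphthalen-1-yl]octa-3,5-dien-1-ol | CC1=C(CC/C(C)=C/C=C/[C@@H](C)CO)[C@@]2(C)CCCC(C)(C)[C@@H]2CC1 | intermediate
34 | (2R,3E,5E)-2,6-dimethyl-8-[(4aS,8aS)-2,5,5,8a-tetramethyl-3,4,4a,5,6,7,8,8a-octahydronaphthalen-1-yl]octa-3,5-dienal (formed in situ) | CC1=C(CC/C(C)=C/C=C/[C@@H](C)C=O)[C@@]2(C)CCCC(C)(C)[C@@H]2CC1 | intermediate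
35 | (2R,3E,5E)-2,6-dimethyl-8-[(4aS,8aS)-2,5,5,8a-tetramethyl-3,4,4a,5,6,7,8,8a-octahydronaphthalen-1-yl]octa-3,5-dienoic acid (CNP0106052.1) | CC1=C(CC/C(C)=C/C=C/[C@@H](C)C(=O)O)[C@@]2(C)CCCC(C)(C)[C@@H]2CC1 | target

Total step count: 18. Longest linear sequence: 15 (steps 1–12 and 16–18); steps 13–15 form the three-step branch to vinyl iodide 30.

Steps most likely to fail

1. Step 7 (key step). What may go wrong:
- The hindered β,β-disubstituted enal may condense with the catalyst too slowly.
- The dienophile carbon that becomes quaternary C10 may be too unreactive.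
- Deprotonation of the iminium ion to a dienamine would erase the 2E geometry and leak material into the cis-fused series.
- Facial discrimination at a fully substituted β-carbon is unproven.

Fallback (known chemistry, from 14 back to 17): Pinnick oxidation of 14 (NaClO2, NaH2PO4, 2-methylbut-2-ene) should give (2E,8E,10E)-3,7,7-trimethyldodeca-2,8,10-trienoic acid F1. Its pivaloyl mixed anhydride (t-BuCOCl, Et3N) acylates (4S)-4-benzyl-1,3-oxazolidin-2-one (LiCl, Et3N) to the trienoyl imide F2. Me2AlCl (1.5 equiv, CH2Cl2, −30 → 0 °C) then promotes the auxiliary-controlled intramolecular Diels–Alder reaction of the chelated s-cis imide. The diene adds anti to the benzyl group and endo, which is expected to give the same 5S,10S trans-fused skeleton as the cycloadduct imide F3. LiBH4 (Et2O, 1 equiv H2O) releases the auxiliary and gives the drim-6-en-11-ol F4, and Dess–Martin oxidation returns 17.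

2. Step 9. What may go wrong: enolisation of the neopentyl-type aldehyde toward C9 may be slow, so that dehydrogenation stalls or oxidation at other C–H bonds competes at the temperature needed.

Fallback (from 18 back to 19): enamine-mediated α-selenenylation (N-(phenylselanyl)phthalimide, pyrrolidine cat., CH2Cl2, rt) should place selenium on the less hindered α face of C9 and give the 9α-(phenylselanyl) aldehyde F5. Oxidation with H2O2/pyridine (CH2Cl2, 0 °C → rt) gives the selenoxide F6, which has a syn β-hydrogen only at C8 (8α-H) and should eliminate at room temperature to 19.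

3. Step 18. What may go wrong: the transient β,γ-unsaturated aldehyde may enolise, which would epimerise C17 or move C15=C16 into conjugation, and hypochlorite may chlorinate the electron-rich alkenes.

Fallback (from 30, with 25 as partner, back to 35): the carboxyl group is installed on the small fragment before coupling. Bu4NF converts 30 into (2R,3E)-4-iodo-2-methylbut-3-en-1-ol F7. Jones oxidation (CrO3, H2SO4, acetone, 0 °C; acidic, so no base-induced epimerisation) gives (2R,3E)-4-iodo-2-methylbut-3-enoic acid F8. Mitsunobu esterification with 2-(trimethylsilyl)ethanol (PPh3, DIAD) gives the 2-(trimethylsilyl)ethyl ester F9. The carboalumination/coupling of step 16 is then run on 25 with F9 in place of 30 and should give the 2-(trimethylsilyl)ethyl ester of the target F10. Bu4NF (THF, 0 °C) fragments this ester directly to the carboxylate, whose α-position is no longer acidic, and mild acidification gives 35.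

Further compounds

F1 | step 7 | (2E,8E,10E)-3,7,7-trimethyldodeca-2,8,10-trienoic acid | OC(=O)/C=C(\C)CCCC(C)(C)/C=C/C=C/C
F2 | step 7 | (4S)-4-benzyl-3-[(2E,8E,10E)-3,7,7-trimethyldodeca-2,8,10-trienoyl]-1,3-oxazolidin-2-one | O=C(/C=C(\C)CCCC(C)(C)/C=C/C=C/C)N1[C@@H](Cc2ccccc2)COC1=O
F3 | step 7 | (4S)-4-benzyl-3-{[(1S,2S,4aS,8aS)-2,5,5,8a-tetramethyl-1,2,4a,5,6,7,8,8a-octahydronaphthalen-1-yl]carbonyl}-1,3-oxazolidin-2-one | C[C@@H]1[C@H](C(=O)N2[C@@H](Cc3ccccc3)COC2=O)[C@@]4(C)CCCC(C)(C)[C@@H]4C=C1
F4 | step 7 | [(1S,2S,4aS,8aS)-2,5,5,8a-tetramethyl-1,2,4a,5,6,7,8,8a-octahydronaphthalen-1-yl]methanol | C[C@@H]1[C@H](CO)[C@@]2(C)CCCC(C)(C)[C@@H]2C=C1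
F5 | step 9 | (1R,2S,4aS,8aS)-2,5,5,8a-tetramethyl-1-(phenylselanyl)decahydronaphthalene-1-carbaldehyde (SePh on the α face of C9) | C[C@@H]1[C@@](C=O)([Se]c3ccccc3)[C@@]2(C)CCCC(C)(C)[C@@H]2CC1
F6 | step 9 | selenoxide of F5 (mixture at selenium) | C[C@@H]1[C@@](C=O)([Se](=O)c3ccccc3)[C@@]2(C)CCCC(C)(C)[C@@H]2CC1
F7 | step 18 | (2R,3E)-4-iodo-2-methylbut-3-en-1-ol | I/C=C/[C@@H](C)CO
F8 | step 18 | (2R,3E)-4-iodo-2-methylbut-3-enoic acid | I/C=C/[C@@H](C)C(=O)O
F9 | step 18 | 2-(trimethylsilyl)ethyl (2R,3E)-4-iodo-2-methylbut-3-enoate | I/C=C/[C@@H](C)C(=O)OCC[Si](C)(C)C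
F10 | step 18 | 2-(trimethylsilyl)ethyl (2R,3E,5E)-2,6-dimethyl-8-[(4aS,8aS)-2,5,5,8a-tetramethyl-3,4,4a,5,6,7,8,8a-octahydronaphthalen-1-yl]octa-3,5-dienoate | CC1=C(CC/C(C)=C/C=C/[C@@H](C)C(=O)OCC[Si](C)(C)C)[C@@]2(C)CCCC(C)(C)[C@@H]2CC1
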